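The route rests on cutting the interflavanyl bond between C4 of ring C and C6 of ring D. Rings C and F share one pattern (2,3-cis-3,4-trans), so a single 3β-bromo-4α-acetoxyflavan is used twice. One portion is closed to the labile 3α,4α-epoxide. Its C4 is para to O7 and ortho to O1 of ring A, so it ionises like a quinone methide. C6 of ring D of a second, still masked portion (ortho to O7, para to O1) attacks from the β face. One operation thus inverts C3, sets C4 and forms the C–C bond. The precursor is nothing but this bromo acetate.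

Key step: step 6

Convention: flavan numbering is used. The upper unit has rings A (benzo), C (pyran) and B (2-aryl); the lower unit has rings D, F and E in the same sense. α is the face of a pyran ring that carries its 2-aryl group and β is the opposite face. Bn = benzyl.
Assumption: the enantiomer of the tartaric acid-derived catalyst in step 4 is chosen by a test run so that the (S)-configured 2-aryl-2H-chromene results.

Step 1
Reactants: 1 daphnetin (7,8-dihydroxycoumarin)
Product: 2 7,8-bis(benzyloxy)coumarin
Conditions: BnBr (2.5 equiv), K2CO3, DMF, 60 °C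
Reagents that add atoms: benzyl bromide BrCc1ccccc1
Why: Williamson ether synthesis on both catechol hydroxyl groups, with the lactone inert to carbonate and no stereocentre involved.

Step 2
Reactants: 2 7,8-bis(benzyloxy)coumarin
Product: 4 7,8-bis(benzyloxy)-2-ethoxy-2H-chromene (racemic acetal), via lactol 3 (not isolated)
Conditions: i-Bu2AlH (1.1 equiv), CH2Cl2, −78 °C; aq. potassium sodium tartrate; crude lactol in EtOH, PPTS (cat.), 4 Å MS, rt
Reagents that add atoms: ethanol CCO
Why: Partial lactone reduction with i-Bu2AlH at low temperature stops at the lactol, which undergoes acid-catalysed acetalisation through the O7-stabilised benzopyrylium ion; the racemic acetal centre is erased in step 4.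

Step 3
Reactants: 5 4-bromo-1,2-bis(benzyloxy)benzene
Product: 8 diethyl [3,4-bis(benzyloxy)phenyl]boronate, via aryllithium 6 (not isolated), via lithium aryltriethoxyborate 7 (not isolated)
Conditions: n-BuLi, THF, −78 °C; B(OEt)3, −78 °C to rt; HCl (1.0 equiv, Et2O), 0 °C; filter, concentrate
Reagents that add atoms: triethyl borate CCOB(OCC)OCC
Why: Bromine–lithium exchange, borylation with a trialkyl borate and protonolysis of the ate complex with one equivalent of anhydrous HCl is the standard access to dialkyl arylboronates, and benzyl ethers tolerate n-BuLi at −78 °C.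

Step 4
Reactants: 4 7,8-bis(benzyloxy)-2-ethoxy-2H-chromene; 8 diethyl [3,4-bis(benzyloxy)phenyl]boronate
Product: 9 (2S)-7,8-bis(benzyloxy)-2-[3,4-bis(benzyloxy)phenyl]-2H-chromene (flav-3-ene with 2α-aryl group)
Conditions: 8 (1.5 equiv), 4-(dibenzylamino)-2,3-dihydroxy-4-oxobutanoic acid (one enantiomer, 5 mol %), Yb(OTf)3 (5 mol %), EtOAc, −20 °C
Reagents that add atoms: none
Why: Enantioselective addition of an aryl boronate to a chromene acetal under chiral dihydroxy acid/lanthanide triflate co-catalysis: the acetal ionises to the achiral benzopyrylium ion, and the chiral dioxaborolane ate complex formed from 8 and the catalyst delivers the aryl group to one face of C2, which sets the only catalyst-controlled stereocentre of the route.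

Step 5
Reactants: 9 (2S)-flav-3-ene
Product: 10 (2R,3R,4R)-7,8-bis(benzyloxy)-2-[3,4-bis(benzyloxy)phenyl]-3-bromochroman-4-yl acetate (2α-aryl/3β-Br/4α-OAc; 2,3-trans-3,4-trans)
Conditions: NBS (1.05 equiv), AcOH/CH2Cl2 (1:5), −10 °C, dark
Reagents that add atoms: N-bromosuccinimide O=C1CCC(=O)N1Br; acetic acid CC(=O)O
Why: Acetoxybromination (the first stage of a Prévost–Woodward sequence): the bromine electrophile adds to C3 on the β face anti to the 2α-aryl group, and acetic acid captures the O7/O1-stabilised C4 cation anti to bromine, which sets 3β-Br and 4α-OAc.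

Step 6
Reactants: 10 bromo acetate (first portion; becomes rings A, C, B); 10 bromo acetate (second portion; becomes rings D, F, E)
Product: 12 octa-O-benzyl dimer with 3α-OH and 4β-aryl in ring C and unchanged 3β-Br/4α-OAc in ring F, via epoxide 11 (not isolated)
Conditions: (a) first portion of 10, NaOMe (1.0 equiv), THF, −20 to 0 °C; (b) cannula-filter slowly into second portion of 10 (3 equiv) in (CF3)2CHOH/CH2Cl2 (1:2), −20 to 0 °C; aq. NaHCO3
Reagents that add atoms: none
Why: Methoxide removes the acetyl group of the first portion of 10 and the 4α-alkoxide displaces the antiperiplanar 3β-bromide (3-exo-tet, the only ring closed here and a transient one), which inverts C3 and gives the α-epoxide 11 that direct epoxidation of 9, anti to the 2-aryl group, could not give. Hydrogen bonding by (CF3)2CHOH then loosens the C4–O bond, because C4 is para to O7 and ortho to O1 of ring A and the charge is spread as in a quinone methide, and C6 of ring D of the second portion attacks and rearomatises by passing its proton to the 3α-oxygen. The closest known reaction types are the Friedel–Crafts opening of aryl epoxides by electron-rich arenes in fluorinated alcohols and the coupling of flavan-4-yl cations with flavan A rings in proanthocyanidin synthesis. C4 is set by attack on the β face, anti to the leaving α-oxygen and away from the 2α-aryl group, so that an SN2-like and an SN1-like course lead to the same 3,4-trans product, while C2 of both portions is untouched. Chemoselectivity rests on the mask: only the strained epoxide ionises under these mild conditions, whereas the C4–OAc bond of the nucleophile is retarded by the neighbouring bromine and the nucleophile has no free hydroxyl group that could form an ether link. Regioselectivity rests on ring D, where C6 is the only position activated by two conjugated oxygens (C5 answers only to the twisted O8 and is peri-hindered; rings B and E have one para donor each), and the excess of recoverable 10 keeps 11 from alkylating ring A of the product.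

Step 7
Reactants: 12 octa-O-benzyl dimer (ring F bromo acetate)
Product: 14 octa-O-benzyl-epimesquitol-(4β→6)-epimesquitol-4β-ol, via ring F epoxide 13 (not isolated)
Conditions: LiOH (3 equiv), THF/H2O (4:1), 0 °C to rt, Ar
Reagents that add atoms: water O
Why: Saponification of the benzylic acetate frees the 4α-alkoxide, which repeats the 3-exo-tet closure to the α-epoxide 13, and hydroxide/water opens it at benzylic C4 of ring F from the β face (anti epoxide hydrolysis), so that 3α-OH and 4β-OH arise by the same double inversion as in ring C.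

Step 8
Reactants: 14 octa-O-benzyl-epimesquitol-(4β→6)-epimesquitol-4β-ol
Product: 15 epimesquitol-(4β→6)-epimesquitol-4β-ol (target; upper unit 2R,3R,4S; lower unit 2R,3R,4S)
Conditions: H2 (1 atm), Pd(OH)2/C, THF/H2O (9:1), rt, stopped at the calculated uptake; filtration under Ar; Sephadex LH-20
Reagents that add atoms: none
Why: Catalytic hydrogenolysis of aryl benzyl ethers under strictly neutral conditions should be much faster than cleavage of the secondary benzylic C4–OH of ring F or of the C4–C6 diarylmethine bond (as in the final debenzylations of arylethanolamines and of proanthocyanidins), and no stereocentre is touched.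

Compound list
1 | daphnetin (7,8-dihydroxycoumarin) | O=C1C=Cc2ccc(O)c(O)c2O1 | starting material
2 | 7,8-bis(benzyloxy)coumarin | O=C1C=Cc2ccc(OCc3ccccc3)c(OCc3ccccc3)c2O1 | intermediate
3 | 7,8-bis(benzyloxy)-2H-chromen-2-ol (lactol, racemic, not isolated) | OC1C=Cc2ccc(OCc3ccccc3)c(OCc3ccccc3)c2O1 | intermediate
4 | 7,8-bis(benzyloxy)-2-ethoxy-2H-chromene (racemic) | CCOC1C=Cc2ccc(OCc3ccccc3)c(OCc3ccccc3)c2O1 | intermediate
5 | 4-bromo-1,2-bis(benzyloxy)benzene | Brc1ccc(OCc2ccccc2)c(OCc2ccccc2)c1 | starting material
6 | [3,4-bis(benzyloxy)phenyl]lithium (not isolated) | [Li]c1ccc(OCc2ccccc2)c(OCc2ccccc2)c1 | intermediate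
7 | lithium [3,4-bis(benzyloxy)phenyl]triethoxyborate (not isolated) | [Li+].CCO[B-](OCC)(OCC)c1ccc(OCc2ccccc2)c(OCc2ccccc2)c1 | intermediate
8 | diethyl [3,4-bis(benzyloxy)phenyl]boronate | CCOB(OCC)c1ccc(OCc2ccccc2)c(OCc2ccccc2)c1 | intermediate
9 | (2S)-7,8-bis(benzyloxy)-2-[3,4-bis(benzyloxy)phenyl]-2H-chromene | O(Cc1ccccc1)c1ccc([C@H]2Oc3c(ccc(OCc4ccccc4)c3OCc3ccccc3)C=C2)cc1OCc1ccccc1 | intermediate
10 | (2R,3R,4R)-7,8-bis(benzyloxy)-2-[3,4-bis(benzyloxy)phenyl]-3-bromochroman-4-yl acetate (2α-aryl, 3β-Br, 4α-OAc) | O(Cc1ccccc1)c1ccc([C@H]2Oc3c(ccc(OCc4ccccc4)c3OCc3ccccc3)[C@@H](OC(C)=O)[C@@H]2Br)cc1OCc1ccccc1 | intermediate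
11 | (2R,3R,4R)-7,8,3',4'-tetrakis(benzyloxy)-3,4-epoxyflavan (3α,4α-epoxide, cis to the 2-aryl group, not isolated) | O(Cc1ccccc1)c1ccc([C@H]2Oc3c(ccc(OCc4ccccc4)c3OCc3ccccc3)[C@H]3O[C@@H]23)cc1OCc1ccccc1 | intermediate
12 | octa-O-benzyl dimer: ring C 2α-aryl, 3α-OH, 4β-(C6 of ring D); ring F 2α-aryl, 3β-Br, 4α-OAc | O(Cc1ccccc1)c1ccc([C@H]2Oc3c(ccc(OCc4ccccc4)c3OCc3ccccc3)[C@H](c3cc4c(c(OCc5ccccc5)c3OCc3ccccc3)O[C@H](c3ccc(OCc5ccccc5)c(OCc5ccccc5)c3)[C@@H](Br)[C@@H]4OC(C)=O)[C@H]2O)cc1OCc1ccccc1 | intermediate
13 | octa-O-benzyl dimer with 3α,4α-epoxide in ring F (not isolated) | O(Cc1ccccc1)c1ccc([C@H]2Oc3c(ccc(OCc4ccccc4)c3OCc3ccccc3)[C@H](c3cc4c(c(OCc5ccccc5)c3OCc3ccccc3)O[C@H](c3ccc(OCc5ccccc5)c(OCc5ccccc5)c3)[C@@H]3O[C@H]43)[C@H]2O)cc1OCc1ccccc1 | intermediate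
14 | octa-O-benzyl-epimesquitol-(4β→6)-epimesquitol-4β-ol (same spatial arrangement as 15) | O(Cc1ccccc1)c1ccc([C@H]2Oc3c(ccc(OCc4ccccc4)c3OCc3ccccc3)[C@H](c3cc4c(c(OCc5ccccc5)c3OCc3ccccc3)O[C@H](c3ccc(OCc5ccccc5)c(OCc5ccccc5)c3)[C@H](O)[C@H]4O)[C@H]2O)cc1OCc1ccccc1 | intermediate
15 | epimesquitol-(4β→6)-epimesquitol-4β-ol (both pyran rings 2,3-cis-3,4-trans) | Oc1ccc([C@H]2Oc3c(ccc(O)c3O)[C@H](c3cc4c(c(O)c3O)O[C@H](c3ccc(O)c(O)c3)[C@H](O)[C@H]4O)[C@H]2O)cc1O | target

Total step count: 8. Longest linear sequence: 7 steps (1, 2, 4, 5, 6, 7, 8).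

Steps most likely to fail

Step 6. The benzylated ring D may be too weak a nucleophile. The ionised epoxide would then be lost to hydride shift towards the 3-ketone, to solvent capture or to oligomerisation. The fallback changes to free phenols and thiophilic activation, both known for this class.
- It sets out from 10. Treatment with LiOH in aqueous THF (as in step 7) should give tetra-O-benzylisomelacacidin F1.
- Hydrogenolysis over Pd(OH)2/C should give isomelacacidin F2.
- Part of F2 is heated with phenylmethanethiol and AcOH in EtOH to give 4β-benzylsulfanylepimesquitol F3.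
- F3 and an excess of F2 are coupled with AgBF4 in THF at 0 °C. The free 7-OH raises the nucleophilicity of C6 of ring D, and the neutral medium leaves the 4β-OH alone.
- The fallback comes back to the route at 15.

Step 4. Facial discrimination may be insufficient. The very electron-rich 2-arylchromene may also racemise through reversible C2–O1 ionisation under the Lewis acid. A small shortfall would be corrected in step 6, because the minor enantiomer is channelled mostly into separable heterochiral dimers. The fallback replaces asymmetric arylation by kinetic resolution.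
- It sets out from 4 and 8. BF3·OEt2 (cat.) in CH2Cl2 at −78 °C should give the racemic flav-3-ene F4.
- A Jacobsen–Katsuki epoxidation then consumes the (R)-alkene as its 2,3-trans epoxide F5. The reagents are one enantiomer of [N,N'-bis(3,5-di-tert-butylsalicylidene)cyclohexane-1,2-diaminato]manganese chloride (trivalent manganese), mCPBA and N-methylmorpholine N-oxide in CH2Cl2 at −78 °C.
- For the (R)-alkene, catalyst preference and attack anti to the aryl group coincide.
- The unreacted (S)-alkene is recovered, and the fallback comes back at 9.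

Step 8. Over-reduction may remove the benzylic 4β-OH of ring F, or acid traces on the catalyst may ionise it. The fallback shields the alcohols first.
- It sets out from 14. TBSOTf and 2,6-lutidine in CH2Cl2 should give the tris(tert-butyldimethylsilyl) ether F6.
- Hydrogenolysis then gives the octaphenol tris(silyl ether) F7.
- Et3N·3HF in THF/MeCN removes the silyl groups under nearly neutral conditions.
- The fallback comes back at 15.

Further compounds
F1 | step 6 | (2R,3R,4S)-7,8-bis(benzyloxy)-2-[3,4-bis(benzyloxy)phenyl]chromane-3,4-diol (tetra-O-benzylisomelacacidin) | O(Cc1ccccc1)c1ccc([C@H]2Oc3c(ccc(OCc4ccccc4)c3OCc3ccccc3)[C@H](O)[C@H]2O)cc1OCc1ccccc1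
F2 | step 6 | (2R,3R,4S)-2-(3,4-dihydroxyphenyl)chromane-3,4,7,8-tetraol (isomelacacidin) | Oc1ccc([C@H]2Oc3c(ccc(O)c3O)[C@H](O)[C@H]2O)cc1O
F3 | step 6 | (2R,3S,4S)-4-(benzylsulfanyl)-2-(3,4-dihydroxyphenyl)chromane-3,7,8-triol (4β-benzylsulfanylepimesquitol) | Oc1ccc([C@H]2Oc3c(ccc(O)c3O)[C@H](SCc3ccccc3)[C@H]2O)cc1O
F4 | step 4 | racemic 7,8-bis(benzyloxy)-2-[3,4-bis(benzyloxy)phenyl]-2H-chromene | O(Cc1ccccc1)c1ccc(C2Oc3c(ccc(OCc4ccccc4)c3OCc3ccccc3)C=C2)cc1OCc1ccccc1
F5 | step 4 | (2S,3R,4R)-7,8,3',4'-tetrakis(benzyloxy)-3,4-epoxyflavan (epoxide trans to the 2-aryl group, from the (R)-alkene) | O(Cc1ccccc1)c1ccc([C@@H]2Oc3c(ccc(OCc4ccccc4)c3OCc3ccccc3)[C@H]3O[C@@H]23)cc1OCc1ccccc1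
F6 | step 8 | octa-O-benzyl-tris-O-(tert-butyldimethylsilyl) derivative of 15 (silyl ethers at O3 of ring C and O3, O4 of ring F) | O(Cc1ccccc1)c1ccc([C@H]2Oc3c(ccc(OCc4ccccc4)c3OCc3ccccc3)[C@H](c3cc4c(c(OCc5ccccc5)c3OCc3ccccc3)O[C@H](c3ccc(OCc5ccccc5)c(OCc5ccccc5)c3)[C@H](O[Si](C)(C)C(C)(C)C)[C@H]4O[Si](C)(C)C(C)(C)C)[C@H]2O[Si](C)(C)C(C)(C)C)cc1OCc1ccccc1
F7 | step 8 | tris-O-(tert-butyldimethylsilyl) derivative of 15 with all eight phenols free | Oc1ccc([C@H]2Oc3c(ccc(O)c3O)[C@H](c3cc4c(c(O)c3O)O[C@H](c3ccc(O)c(O)c3)[C@H](O[Si](C)(C)C(C)(C)C)[C@H]4O[Si](C)(C)C(C)(C)C)[C@H]2O[Si](C)(C)C(C)(C)C)cc1O
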